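Midnight was the run I had to go on when asked to compare grey with violet. In these flasks first end groups couple with second end groups to give links and by-product, and links can pass into the isomer of the product.

| flask | first end groups | second end groups | temperature | remark | time |
|---|---|---|---|---|---|
| midnight | 0.015 M | 0.90 equiv (fed, over 12 d) | −10 °C | run made earlier |  |
| grey | 0.010 M | 0.230 equiv (fed, over 12 d) |  | at −10 °C throughout | 30 d |
| violet | 0.010 M | 0.900 equiv (fed, over 12 d) |  | at −10 °C until 12 d, from then on at 10 °C | 30 d |

- the flask that ends with the higher amount of links, in percent of the first end groups charged, or "neither" when 2 percentage points or less lies between them (grey / violet / neither)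
- final links, as a percentage of the first end groups charged, in grey
- final links, as a percentage of the first end groups charged, in violet

- amounts and yields of links count crystals too
- given per volume of solution although it is solid: crystals
- what was read earlier has a scatter of 1 percentage point, one standard deviation
- steps thought possible: first end groups + second end groups <-> links + by-product; links <-> isomer of the product; crystals <-> links
- the earlier runs do not show what temperature does; that part of a forecast is a guess

midnight run (percent of the first end groups charged)

| time / d | links / % | first end groups / % |
|---|---|---|
| 0.500 | 2.7 | 97.3 |
| 0.833 | 3.9 | 94.5 |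
| 1.04 | 5.7 | 92.6 |
| 1.67 | 9.3 | 88.8 |
| 2.50 | 12.3 | 83.1 |
| 4.00 | 18.6 | 74.3 |
| 6.00 | 23.6 | 62.4 |

(readings scatter by 1 percentage point)

I read the last two rows of the table, setting the first end groups lost against the links found. At 4.00 d the midnight run had lost 25.7% and held 18.6% of links; at 6.00 d it had lost 37.6% and held 23.6%. I took the gap between lost and found for isomer. So I carried one quantity, s, the links as a share of the first end groups reacted (the selectivity), which the last row reads at 62.8%. That reading was lower than the row before, and with a scatter of 1 percentage point I could not say that s had stopped falling, but I committed to it as a balance between links and isomer.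

The last row also gave the amount reacted against the dose: 0.450 of second end groups had gone in by then. In that proportion, grey reacts 19.2% and my s gives 12.1% of links. Violet reacts 75.2% and gives 47.2%, though its warming is a guess.

The forecast also chose violet, but its figures stood lower than mine: 1% for grey (0.1% to 4%) and 5% for violet (0.3% to 16%). Its ground for violet ending higher was: “A finite isomer equilibrium would leave more, scaling with the larger total”.

The flasks gave violet as the higher, with 37.7% of links in violet against 14.1% in grey.

    first end groups + second end groups ⇌ links + by-product (K = 2.40, k = 47.0 M⁻¹ h⁻¹, Ea = 58.0 kJ mol⁻¹, ΔH = −31.0 kJ mol⁻¹)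
    links ⇌ isomer of the product (K = 0.520, k = 0.0620 h⁻¹, Ea = 94.0 kJ mol⁻¹, ΔH = −17.0 kJ mol⁻¹)
    crystals ⇌ links, rate k3*(cs3 - [links]) while solid is left; crystals form when [links] > cs3 (solubility = 6.20 mM, k = 1.00 h⁻¹)
    (constants at −10 °C)

In grey, links stood at 14.1% at 12.0 d and at 14.1% at 30.0 d, and my s on the 21.4% reacted gives 13.4%. Violet ended with s at 76.9% on 49.0% reacted. The neighbouring flask is violet with 3.60 equiv of second end groups. It reacted 80.0%, so the s of violet gives 61.6% of links, and that neighbouring flask ended with 61.6%.

The readings come from a simulation from invented constants, noise included.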